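The steady rate of E in Sunday's run is 1.96 times that in Saturday's run, for a step from 20 °C to 45 °C. That ratio needs explaining.

all flasks: D 200 mM (held)
- Saturday's: L 1 M; temperature 20 °C; run made earlier
- Sunday's: L 1 M; temperature 45 °C; run made earlier
- oak: L 2.0 M; temperature 65 °C; time 3.0 min
- larch: L 2.0 M; temperature 25 °C; time 3.0 min

- Saturday's (time / s: E / %, L / %): 20.0: 0.7, 99.1; 40.0: 3.2, 96.8; 50.0: 4.4, 95.8; 80.0: 8.8, 91.7; 90.0: 10.5, 90.3; 120: 14.8, 85.4
- Sunday's (time / s: E / %, L / %): 10.0: 1.1, 98.3; 15.0: 2.6, 97.1; 20.0: 3.6, 95.9; 30.0: 6.9, 93.0; 40.0: 9.7, 90.7

(readings scatter by 0.3 percentage points)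

- which one finishes higher in amount of E, in percent of the L charged ("neither" within 2 percentage points) (oak / larch / neither)
- amount of E at the end, in percent of the L charged, oak
- amount of E at the end, in percent of the L charged, larch

- at the start none of D is in solution

**What do the readings give?** Draw a straight line through the second and the last E reading of each run. Let r be its slope as a concentration per time, and τ, the lag, the time at which it crosses zero. Saturday's run gives r = 1.45 mM/s and τ = 17.9 s. Sunday's run gives r = 2.84 mM/s and τ = 5.85 s.

**Why a lag?** None of D is in solution at the start, so my guess is that D must dissolve first. Suppose it enters at k(c_sat − c), where c is its dissolved concentration and c_sat its saturation value, and reacts at bc. Then c levels off with τ = 1/(k + b), and r = k·c_sat·(1 − kτ).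

**What does that buy?** It makes r fall in a straight line with τ. The line's value at no lag is G, the supply ceiling, k·c_sat, the rate at which D enters empty solution: G = 3.51 mM/s.

**Two points make any line. Why trust it?** Not closely: I assume k is the same at both temperatures, and each lag carries the scatter of 0.3 percentage points.

**Oak?** Sunday's run already reached 80.9% of G. Oak is hotter than that run and holds twice its L, so I take dissolving as the rate-limiting step. By my reckoning L then falls by about G·t, which leaves 68.4% of the L and makes 31.6% E.

**Larch?** Its temperature, 25 °C, stands near that of Saturday's run, whose rate is less than G, though larch holds twice the L of that run. I expect larch below my oak figure, and oak ahead.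

The forecast says oak, with 51% (37% to 64%) for oak and 23% (13% to 29%) for larch: “I lean towards first order but shade the estimates down.” My oak figure lies below its range.

Oak ends at 32.9% and larch at 21.2%, so oak finishes higher.

    D ⇌ Q, rate k1*(csat - [Q]) (kL = 0.0191 /s)
    L + Q → E (k = 0.0232 /M/s, Ea = 57.0 kJ/mol)
    (constants at 25 °C)

Q, the dissolved D, stands at 0.00773 M at the end of oak, against 0.0674 M in larch. Oak's average rate of E over its run is 3.66 mM/s, a little more than G = 3.51 mM/s as read from the two runs. The neighbour flask is oak with 1.2 M of L: G·t leaves 47.3% of its L, and that flask holds 47.5% of it at 3.00 min.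

The data stem from a simulated flask for an exercise; the scatter is artificial.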